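Count what is missing.

| flask | substrate | remark | time |
|---|---|---|---|
| delta | 0.028 M | run made earlier |  |
| zeta | 0.044 M | run made earlier |  |
| larch | 0.020 M |  | 2.5 min |
| maple | 0.020 M |  | 6.0 min |
| ash | 0.020 M |  | 15 min |

| run | time / s | target / % | substrate / % |
|---|---|---|---|
| delta | 10.0 | 0 | 35 |
| delta | 15.0 | 0 | 21 |
| delta | 25.0 | 3 | 14 |
| delta | 40.0 | 7 | 6 |
| delta | 50.0 | 12 | 2 |
| delta | 80.0 | 22 | 1 |
| delta | 90.0 | 22 | 0 |
| zeta | 12.0 | 3 | 25 |
| zeta | 25.0 | 3 | 10 |
| zeta | 40.0 | 5 | 6 |
| zeta | 50.0 | 8 | 3 |
| zeta | 60.0 | 13 | 2 |
| zeta | 80.0 | 18 | 3 |
| zeta | 90.0 | 21 | 1 |

(readings scatter by 2 percentage points)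

- the analysis behind the earlier runs scatters by 2 percentage points, standard deviation

* which of the two there is more of at the end, larch (target / isomer of the product)
* which of the two there is more of at the end, maple (target / isomer of the product)
* which of the two there is more of at the end, ash (target / isomer of the product)
* how much target is there at the end, in percent of the substrate charged: larch
* how much target is there at the end, in percent of the substrate charged: maple
* how much target is there at the end, in percent of the substrate charged: ash

Watch the gap. The unseen share is the fraction of the charge that is neither substrate nor target, the open gap in the mass balance. In the delta run at 90.0 s this share reads 78.0%, and the zeta run at 90.0 s reads 78.0%, and those parts of the two charges stand in forms not read. Between 50.0 s and 90.0 s in delta, substrate lost 2 percentage points, less than the 10 points that target gained, so target is then fed from the unseen share. The substrate reading therefore does not mark the end of the change in delta.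

A reckoning made here, apart from the forecast, follows the fraction left. In delta the unseen share fell from 86.0% to 78.0%, a reading that carries the scatter and gives a half-life of 4.73 min. If the pace read in delta holds in larch and ash and the whole share feeds target, the unseen share should stand at 67.4% at the end of larch and 10.8% at the end of ash.

The forecast puts isomer of the product ahead in larch and target ahead in maple and ash, with target at 35%, 64% and 88%. Of long times it says: “any equilibrium ceiling or later loss is invisible”.

Larch ends with 28.7% of target and 18.2% of isomer of the product, maple with 16.9% and 34.2%, ash with 14.6% and 36.6%.

    substrate → intermediate A (k = 0.0370 s⁻¹)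
    2 substrate → self-condensation product (k = 2.20 M⁻¹ s⁻¹)
    intermediate A → intermediate B (k = 0.0440 s⁻¹)
    target ⇌ isomer of the product (K = 2.50, k = 0.00740 s⁻¹)
    intermediate B → target (k = 0.0280 s⁻¹)

The unseen share stands at 71.2% at the end of larch, against 67.4% reckoned, and at 85.4% at the end of ash, against 10.8%. Ten times the time takes target in larch down to 14.6% and in maple to 14.6%, so neither has come to rest, while ash stays at 14.6%. The neighbour of ash, charged with 0.080 M of substrate, ends with 7.07% of target and an unseen share of 92.9%.

Readings and results come from a simulation on assumed constants, noise included.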